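**Retrosynthetic overview**
1. Target ⇐ thermal sulfoxide elimination of a (2S,3R)-3-phenylsulfanylchroman ⇐ enantioselective sulfenoetherification of an (E)-C-allylated resorcinol (pyran ring closed last, chromene C2 set here).
2. C-allylated resorcinol ⇐ Friedel–Crafts allylation of 4,5,6-trimethoxybenzene-1,3-diol with the (E)-allylic alcohol side chain.
3. The arene ⇐ squaric acid + tert-butyl vinyl ether by cyclobutenone thermolysis (benzene ring formed second).
4. Allylic alcohol ⇐ terminal alkyne (carboalumination/hydroxymethylation) ⇐ exocyclic alkene ⇐ 2,2,6-trisubstituted cyclohexanone (Peterson olefination).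
5. Cyclohexanone ⇐ key catalyst-controlled ring expansion of 2-methylcyclopentanone by 5-diazohex-1-yne (cyclohexane ring and both of its stereocentres formed first).

Assumption: the SMILES is read as (2S)-2-{2-[(1R,3R)-1,3-dimethyl-2-methylidenecyclohexyl]ethyl}-6,7,8-trimethoxy-2-methyl-2H-chromen-5-ol (ring methyls trans), and hex-5-yn-2-one, racemic 2-methylcyclopentanone, squaric acid and tert-butyl vinyl ether are taken as commercial.

**Route**

Step 1
Reactants: 1 hex-5-yn-2-one
Product: 2 hex-5-yn-2-one hydrazone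
Conditions: N2H4·H2O (10 equiv), EtOH, 23 °C
Reagents that add atoms: hydrazine, NN
Why: Hydrazone condensation of the methyl ketone, with excess hydrazine suppressing azine formation; no stereocentre is formed.

Step 2
Reactants: 2 hex-5-yn-2-one hydrazone; 3 (±)-2-methylcyclopentan-1-one
Product: 5 (2R,6R)-2-(but-3-yn-1-yl)-2,6-dimethylcyclohexan-1-one, via 5-diazohex-1-yne 4 (not isolated)
Conditions: activated MnO2, MgSO4, CH2Cl2, −20 °C, cold filtration; then Sc(OTf)3 (10 mol%), pipecolic-acid-derived N,N'-dioxide bis(2,6-diisopropylanilide) ligand (12 mol%; the enantiomer that gives 2R,6R), 3 (3 equiv), 4 Å MS, CH2Cl2, −60 °C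
Reagents that add atoms: none
Why: Proposed new method: enantio- and diastereoselective Lewis-acid-catalysed diazoalkane–ketone homologation (Tiffeneau–Demjanov-type ring expansion) run as a kinetic resolution of the cheap racemic ketone used in excess: the chiral Sc(OTf)3–N,N'-dioxide complex binds the ketone, the diazo carbon of 4 adds anti to the 2-methyl group on the carbonyl face left open by the ligand (so only (R)-3 is matched), the ligand wall also fixes the diazo enantioface (butynyl chain away from the anilide arm), and in the diazonium alkoxide the less substituted C1–C5 bond antiperiplanar to N2+ shifts to the diazonium carbon with loss of N2, which forms the six-membered ring and the quaternary centre C2 (R) while C6 (R, the former C2 of 3) is not touched; the closest known chemistry is the racemic Sc(OTf)3-catalysed ring expansion of cycloalkanones with disubstituted diazoalkanes and the Sc(OTf)3/N,N'-dioxide-catalysed asymmetric homologation with α-alkyl α-diazo esters, neither shown for an all-alkyl diazoalkane nor for resolving an α-branched ketone.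

Step 3
Reactants: 5 (2R,6R)-2-(but-3-yn-1-yl)-2,6-dimethylcyclohexan-1-one
Product: 7 (1R,3R)-1-(but-3-yn-1-yl)-1,3-dimethyl-2-methylidenecyclohexane, via β-hydroxysilane 6 (not isolated)
Conditions: Me3SiCH2Li (3 equiv), CeCl3 (3 equiv), THF, −78 → 0 °C; H2O; then KH, THF, 23 °C
Reagents that add atoms: (trimethylsilyl)methyllithium, [Li]C[Si](C)(C)C
Why: Cerium-modified Peterson olefination: the weakly basic organocerium reagent adds to the hindered, enolisable ketone without epimerising C6, and syn-elimination from the potassium alkoxide of 6 gives the exocyclic alkene, the carbinol centre of 6 being destroyed again.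

Step 4
Reactants: 7 (1R,3R)-1-(but-3-yn-1-yl)-1,3-dimethyl-2-methylidenecyclohexane
Product: 10 (2E)-5-[(1R,3R)-1,3-dimethyl-2-methylidenecyclohexyl]-3-methylpent-2-en-1-ol, via alkenyldimethylalane 8 (not isolated), via lithium alkenylaluminate 9 (not isolated)
Conditions: Me3Al (2.5 equiv), Cp2ZrCl2 (25 mol%), CH2Cl2, 0 → 23 °C; then n-BuLi, THF, −78 °C; (CH2O)n, −78 → 23 °C; aqueous work-up
Reagents that add atoms: trimethylaluminium, C[Al](C)C; formaldehyde (as paraformaldehyde), C=O
Why: Negishi carboalumination: zirconocene-catalysed syn addition of Me–Al to the terminal alkyne puts aluminium on the terminal carbon and fixes the (E) geometry, which is kept when the aluminate is hydroxymethylated; the hindered 1,1-disubstituted alkene does not react and no stereocentre is formed.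

Step 5
Reactants: 11 squaric acid (3,4-dihydroxycyclobut-3-ene-1,2-dione)
Product: 12 dimethyl squarate (3,4-dimethoxycyclobut-3-ene-1,2-dione)
Conditions: MeOH, HC(OMe)3, reflux
Reagents that add atoms: methanol, CO
Why: Acid-autocatalysed vinylogous esterification of squaric acid, driven to completion by the orthoester as water scavenger; no stereocentre.

Step 6
Reactants: 12 dimethyl squarate; 13 tert-butyl vinyl ether
Product: 16 4-[1-(tert-butoxy)ethenyl]-2,3,4-trimethoxycyclobut-2-en-1-one (racemic), via 1-(tert-butoxy)ethenyllithium 14 (not isolated), via lithium alkoxide 15 (not isolated)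
Conditions: 13, t-BuLi, THF, −78 → 0 °C; then 12, −78 °C; then MeOTf, −78 → 0 °C
Reagents that add atoms: methyl triflate, COS(=O)(=O)C(F)(F)F
Why: α-Lithiation of the vinyl ether, 1,2-addition to one of the two equivalent carbonyl groups of 12 and O-methylation of the tertiary lithium alkoxide by the hard alkylating agent; the new stereocentre is racemic and disappears on aromatisation in step 7.

Step 7
Reactants: 16 4-[1-(tert-butoxy)ethenyl]-2,3,4-trimethoxycyclobut-2-en-1-one
Product: 18 4,5,6-trimethoxybenzene-1,3-diol, via 5-(tert-butoxy)-2,3,4-trimethoxyphenol 17 (not isolated)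
Conditions: PhMe, 110 °C; then TFA, CH2Cl2, 0 → 23 °C
Reagents that add atoms: none
Why: Moore rearrangement (thermal electrocyclic opening of the cyclobutenone with outward rotation of the 4-methoxy group, 6π ring closure and tautomerisation) builds the pentaoxygenated benzene ring with its one free position between two oxygens, and acidolysis (E1) of the aryl tert-butyl ether frees the second phenol; no stereocentre.

Step 8
Reactants: 10 (2E)-5-[(1R,3R)-1,3-dimethyl-2-methylidenecyclohexyl]-3-methylpent-2-en-1-ol; 18 4,5,6-trimethoxybenzene-1,3-diol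
Product: 19 2-[(2E)-5-[(1R,3R)-1,3-dimethyl-2-methylidenecyclohexyl]-3-methylpent-2-en-1-yl]-4,5,6-trimethoxybenzene-1,3-diol
Conditions: p-TsOH·H2O (5 mol%), 18 (2 equiv), CH2Cl2, 0 °C
Reagents that add atoms: none
Why: Friedel–Crafts allylation: the allyl cation from 10 is trapped at its primary terminus by the only free, doubly ortho-activated carbon of 18, as in the acid-catalysed geranylation of resorcinols, which keeps the (E)-trisubstituted alkene; no stereocentre is formed.

Step 9
Reactants: 19 2-[(2E)-5-[(1R,3R)-1,3-dimethyl-2-methylidenecyclohexyl]-3-methylpent-2-en-1-yl]-4,5,6-trimethoxybenzene-1,3-diol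
Product: 20 (2S,3R)-2-{2-[(1R,3R)-1,3-dimethyl-2-methylidenecyclohexyl]ethyl}-6,7,8-trimethoxy-2-methyl-3-(phenylsulfanyl)-3,4-dihydro-2H-chromen-5-ol
Conditions: N-(phenylsulfanyl)phthalimide (1.1 equiv), BINAM-derived diisopropylamino selenophosphoramide (10 mol%; the enantiomer that gives 2S,3R), HFIP, 0 °C
Reagents that add atoms: N-(phenylsulfanyl)phthalimide, O=C1c2ccccc2C(=O)N1Sc1ccccc1
Why: Lewis-base-catalysed enantioselective sulfenoetherification: the chiral selenophosphoramide delivers PhS+ to one face of the (E)-alkene to give a configurationally stable thiiranium ion, which one of the two equivalent phenol oxygens opens anti at the tertiary carbon (6-endo), so that C2 (S) and C3 (R) are set together and the pyran ring is closed.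

Step 10
Reactants: 20 (2S,3R)-2-{2-[(1R,3R)-1,3-dimethyl-2-methylidenecyclohexyl]ethyl}-6,7,8-trimethoxy-2-methyl-3-(phenylsulfanyl)-3,4-dihydro-2H-chromen-5-ol
Product: 22 (2S)-2-{2-[(1R,3R)-1,3-dimethyl-2-methylidenecyclohexyl]ethyl}-6,7,8-trimethoxy-2-methyl-2H-chromen-5-ol, via sulfoxide 21 (not isolated)
Conditions: mCPBA (1.0 equiv), CH2Cl2, −78 °C; then PhMe, 100 °C
Reagents that add atoms: none
Why: Chemoselective sulfide oxidation followed by thermal syn-elimination of the sulfoxide (Ei); the only β-hydrogens are the benzylic ones at C4, so the C3=C4 bond forms and the quaternary C2 centre, which is not involved, keeps its (S) configuration.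

**Compound list**

1 | hex-5-yn-2-one | CC(=O)CCC#C | starting material
2 | hex-5-yn-2-one hydrazone (E/Z mixture) | CC(=NN)CCC#C | intermediate
3 | (±)-2-methylcyclopentan-1-one (the R enantiomer is consumed) | CC1CCCC1=O | starting material
4 | 5-diazohex-1-yne | CC(=[N+]=[N-])CCC#C | intermediate
5 | (2R,6R)-2-(but-3-yn-1-yl)-2,6-dimethylcyclohexan-1-one | O=C1[C@H](C)CCC[C@]1(C)CCC#C | intermediate
6 | (2R,6R)-2-(but-3-yn-1-yl)-2,6-dimethyl-1-[(trimethylsilyl)methyl]cyclohexan-1-ol (β-hydroxysilane, C1 epimers) | C[Si](C)(C)CC1(O)[C@H](C)CCC[C@]1(C)CCC#C | intermediate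
7 | (1R,3R)-1-(but-3-yn-1-yl)-1,3-dimethyl-2-methylidenecyclohexane | C=C1[C@H](C)CCC[C@]1(C)CCC#C | intermediate
8 | {(1E)-4-[(1R,3R)-1,3-dimethyl-2-methylidenecyclohexyl]-2-methylbut-1-en-1-yl}dimethylalumane (alkenyldimethylalane) | C=C1[C@H](C)CCC[C@]1(C)CC/C(C)=C/[Al](C)C | intermediate
9 | lithium butyl{(1E)-4-[(1R,3R)-1,3-dimethyl-2-methylidenecyclohexyl]-2-methylbut-1-en-1-yl}dimethylaluminate (lithium alkenylaluminate) | [Li+].C=C1[C@H](C)CCC[C@]1(C)CC/C(C)=C/[Al-](C)(C)CCCC | intermediate
10 | (2E)-5-[(1R,3R)-1,3-dimethyl-2-methylidenecyclohexyl]-3-methylpent-2-en-1-ol | C=C1[C@H](C)CCC[C@]1(C)CC/C(C)=C/CO | intermediate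
11 | squaric acid (3,4-dihydroxycyclobut-3-ene-1,2-dione) | OC1=C(O)C(=O)C1=O | starting material
12 | dimethyl squarate (3,4-dimethoxycyclobut-3-ene-1,2-dione) | COC1=C(OC)C(=O)C1=O | intermediate
13 | tert-butyl vinyl ether | C=COC(C)(C)C | starting material
14 | 1-(tert-butoxy)ethenyllithium | [Li]C(=C)OC(C)(C)C | intermediate
15 | lithium 1-[1-(tert-butoxy)ethenyl]-2,3-dimethoxy-4-oxocyclobut-2-en-1-olate (lithium alkoxide, racemic) | [Li+].[O-]C1(C(=C)OC(C)(C)C)C(OC)=C(OC)C1=O | intermediate
16 | 4-[1-(tert-butoxy)ethenyl]-2,3,4-trimethoxycyclobut-2-en-1-one (racemic) | COC1=C(OC)C(OC)(C(=C)OC(C)(C)C)C1=O | intermediate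
17 | 5-(tert-butoxy)-2,3,4-trimethoxyphenol | COc1c(O)cc(OC(C)(C)C)c(OC)c1OC | intermediate
18 | 4,5,6-trimethoxybenzene-1,3-diol | COc1c(O)cc(O)c(OC)c1OC | intermediate
19 | 2-[(2E)-5-[(1R,3R)-1,3-dimethyl-2-methylidenecyclohexyl]-3-methylpent-2-en-1-yl]-4,5,6-trimethoxybenzene-1,3-diol | C=C1[C@H](C)CCC[C@]1(C)CC/C(C)=C/Cc1c(O)c(OC)c(OC)c(OC)c1O | intermediate
20 | (2S,3R)-2-{2-[(1R,3R)-1,3-dimethyl-2-methylidenecyclohexyl]ethyl}-6,7,8-trimethoxy-2-methyl-3-(phenylsulfanyl)-3,4-dihydro-2H-chromen-5-ol | C=C1[C@H](C)CCC[C@]1(C)CC[C@@]1(C)[C@H](Sc2ccccc2)Cc2c(O)c(OC)c(OC)c(OC)c2O1 | intermediate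
21 | (2S,3R)-3-(benzenesulfinyl)-2-{2-[(1R,3R)-1,3-dimethyl-2-methylidenecyclohexyl]ethyl}-6,7,8-trimethoxy-2-methyl-3,4-dihydro-2H-chromen-5-ol (sulfoxide, sulfur epimers) | C=C1[C@H](C)CCC[C@]1(C)CC[C@@]1(C)[C@H](S(=O)c2ccccc2)Cc2c(O)c(OC)c(OC)c(OC)c2O1 | intermediate
22 | (2S)-2-{2-[(1R,3R)-1,3-dimethyl-2-methylidenecyclohexyl]ethyl}-6,7,8-trimethoxy-2-methyl-2H-chromen-5-ol | C=C1[C@H](C)CCC[C@]1(C)CC[C@@]1(C)C=Cc2c(O)c(OC)c(OC)c(OC)c2O1 | target

**Step count and risks**

Total step count: 10. Longest linear sequence: 7 (steps 1, 2, 3, 4, 8, 9, 10).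

The three steps most likely to fail:

Step 2 (the proposed new step). Risks are poor discrimination of methyl against the butynyl chain at the diazo carbon, reaction of the mismatched ketone enantiomer, migration of the substituted α-carbon, and 1,2-hydride shift of the dialkyl diazoalkane to alkenes. The fallback uses known chemistry, sets out from 3 and 4 (made from 2 as before) and comes back at 5. The homologation is run with Sc(OTf)3 alone, the established achiral Lewis-acid ring expansion in which the less substituted carbon migrates. This gives 5 together with its enantiomer, (2S,6S)-2-(but-3-yn-1-yl)-2,6-dimethylcyclohexan-1-one F1, and the two cis-dimethyl isomers, the (2R,6S) isomer F2 and the (2S,6R) isomer F3. The trans pair is separated from the cis pair on silica, DBU equilibration at C6 recycles F2 into 5 (and F3 into F1), and preparative chiral SFC delivers 5. Stereocontrol by catalysis is thus replaced by racemic synthesis and resolution.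

Step 8. Risks are E/Z scrambling of the allyl cation, acid-induced migration of the exocyclic alkene into the ring, and acid cyclisation of 19 to a racemic chroman. The fallback sets out from 10 and 18 and comes back at 19. Alcohol 10 is converted with CBr4 and PPh3 into the allylic bromide, (1R,3R)-1-[(3E)-5-bromo-3-methylpent-3-en-1-yl]-1,3-dimethyl-2-methylidenecyclohexane F4. The monosodium phenoxide of 18 (NaH, toluene) is then C-alkylated by F4 at the carbon between the two oxygens. This is the known ortho-C-allylation of phenoxides in non-polar solvents and involves no cation and no acid.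

Step 9. Risks are insufficient enantioselectivity on this trisubstituted alkene with a free second phenol, and competing sulfenylation of the exocyclic alkene. The fallback sets out from 19 and comes back at 22, replacing steps 9 and 10. Diol 19 is silylated (TBSCl, imidazole) to the bis-silyl ether F5. F5 is epoxidised at the trisubstituted alkene only by Shi epoxidation (fructose-derived ketone, KHSO5 as Oxone, K2CO3, 0 °C) to the (2R,3R)-epoxide F6. TBAF/AcOH then gives the epoxy diol F7, which under CSA catalysis closes 6-endo at the tertiary epoxide carbon with inversion to the (2S,3R)-chroman-3-ol F8. Syn-dehydration of F8 with the Burgess reagent towards the benzylic C4–H gives 22.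

**Further compounds**

F1 | step 2 | (2S,6S)-2-(but-3-yn-1-yl)-2,6-dimethylcyclohexan-1-one | O=C1[C@@H](C)CCC[C@@]1(C)CCC#C
F2 | step 2 | (2R,6S)-2-(but-3-yn-1-yl)-2,6-dimethylcyclohexan-1-one | O=C1[C@@H](C)CCC[C@]1(C)CCC#C
F3 | step 2 | (2S,6R)-2-(but-3-yn-1-yl)-2,6-dimethylcyclohexan-1-one | O=C1[C@H](C)CCC[C@@]1(C)CCC#C
F4 | step 8 | (1R,3R)-1-[(3E)-5-bromo-3-methylpent-3-en-1-yl]-1,3-dimethyl-2-methylidenecyclohexane | C=C1[C@H](C)CCC[C@]1(C)CC/C(C)=C/CBr
F5 | step 9 | {2-[(2E)-5-[(1R,3R)-1,3-dimethyl-2-methylidenecyclohexyl]-3-methylpent-2-en-1-yl]-4,5,6-trimethoxy-1,3-phenylene}bis(oxy)bis[tert-butyl(dimethyl)silane] | C=C1[C@H](C)CCC[C@]1(C)CC/C(C)=C/Cc1c(O[Si](C)(C)C(C)(C)C)c(OC)c(OC)c(OC)c1O[Si](C)(C)C(C)(C)C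
F6 | step 9 | {2-[((2R,3R)-3-{2-[(1R,3R)-1,3-dimethyl-2-methylidenecyclohexyl]ethyl}-3-methyloxiran-2-yl)methyl]-4,5,6-trimethoxy-1,3-phenylene}bis(oxy)bis[tert-butyl(dimethyl)silane] | C=C1[C@H](C)CCC[C@]1(C)CC[C@@]2(C)O[C@@H]2Cc2c(O[Si](C)(C)C(C)(C)C)c(OC)c(OC)c(OC)c2O[Si](C)(C)C(C)(C)C
F7 | step 9 | 2-[((2R,3R)-3-{2-[(1R,3R)-1,3-dimethyl-2-methylidenecyclohexyl]ethyl}-3-methyloxiran-2-yl)methyl]-4,5,6-trimethoxybenzene-1,3-diol | C=C1[C@H](C)CCC[C@]1(C)CC[C@@]2(C)O[C@@H]2Cc2c(O)c(OC)c(OC)c(OC)c2O
F8 | step 9 | (2S,3R)-2-{2-[(1R,3R)-1,3-dimethyl-2-methylidenecyclohexyl]ethyl}-6,7,8-trimethoxy-2-methyl-3,4-dihydro-2H-chromene-3,5-diol | C=C1[C@H](C)CCC[C@]1(C)CC[C@@]1(C)[C@H](O)Cc2c(O)c(OC)c(OC)c(OC)c2O1
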